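# Proposed synthesis of CNP0298337.1: ring F closed at C2=C3 by reductive ester–aldehyde coupling

Rings A, B and C are the upper flavan, rings D, E and F the lower flavan-3-ol, with the usual flavonoid atom numbers. The target is read from its SMILES as (2S,4S) in ring C (2,4-cis) and (2R,3R) in ring F (2,3-cis, epicatechin type).

## The problem

The target is a 4→8 biflavanoid. C4 of a (2S,4S)-4′,7-dihydroxyflavan is bonded to C8 of a (2R,3R)-flavan-3-ol whose ring D is a phloroglucinol ring and whose ring E is a catechol. The four stereocentres form two pairs: the aryl groups at C2 and C4 of ring C are cis, and ring E at C2 and the hydroxyl at C3 of ring F are cis. Within a pair one centre can direct the other, since C2 of ring C can steer a reduction at C4 and C2 of ring F can steer a hydride onto C3. The two pairs lie in different rings on either side of the interflavan bond, so the lower pair needs a chiral reagent or the chiral pool. Ring D is a second difficulty: its three oxygens and two free carbons must be told apart, or the 4→6 isomer results. The compound has six phenols (one an air-sensitive catechol), two benzylic aryl ether bonds (C2–O1) and an electron-rich interflavan bond, all intolerant of strong acid or oxidants. A flavanone precursor of the upper unit also loses its C2 configuration in base through chalcone opening, so the protecting groups must come off under neutral conditions. The feature that enables the key step is the 1,2-dioxygenation of ring F. C2 carries ring E and is bonded to O1, the oxygen on C8a of ring D, and C3 carries the hydroxyl. C2 can therefore be the carbonyl carbon of an aroyl ester on the C8a oxygen and C3 an aldehyde carbon on a two-carbon arm at C4a. A reductive coupling can join these two electrophilic carbons.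

## Retrosynthesis

**Protecting groups.** The target 23 is traced to its hexa-O-benzyl ether 22. All six phenols are masked as benzyl ethers so that one hydrogenolysis frees them without acid or base near the catechol and the interflavan bond. The C3 hydroxyl is made last and needs no protection.

**C3 configuration.** The C3–H bond of 22 is cut to give ketone 21, which comes from the 2,3-trans alcohol 20. Cutting C3–O and C2–H of 20 leads to the 2-aryl-4H-chromene 18. Hydroboration adds H and B to the same face and can only give the trans alcohol, so the cis arrangement is reached by oxidation and a hydride reduction directed by C2. The alternative of a direct cis hydration has no reliable counterpart. Compound 18 has no stereocentre in ring F, so two centres are removed. The forward reaction must choose one face of the C2=C3 bond under reagent control.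

**Ring F (key disconnection).** The C2=C3 bond of 18 is cut to give the ester aldehyde 17. The neighbouring cut at O1–C2 would need a stereodefined leaving group on a benzylic carbon next to the electron-rich ring E, which ionises easily. A cut at C4–C4a would need Friedel–Crafts regiocontrol on ring D. The C2=C3 cut uses the native oxygenation of both carbons and ties the regiochemistry of ring closure to the position of the ester. In 17 ring F is open, the lower half has no stereocentre, and the lower half is assembled from simple aromatic pieces. The forward reaction must reduce the aldehyde before the ester and cyclise faster than it dimerises.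

**Ester and aldehyde.** The aldehyde of 17 is traced to the terminal alkene of 15 (oxidative cleavage of C=C). The ester C–O bond of 15 is cut to give phenol 12 and 3,4-bis(benzyloxy)benzoic acid 13. The fragile arylacetaldehyde is unmasked only in the step before it is used, and the ester has to survive only a near-neutral oxidation.

**C4a side chain.** The C4a–CH2 bond of 12 is cut by a Claisen transform to the allyl ether 11, and the O–allyl bond of 11 is cut to phenol 9 and allyl bromide 10. The rearrangement places the carbon arm ortho to the oxygen the allyl group leaves and frees that same oxygen for acylation. The other ortho position is C8, already occupied by the upper unit, so only C4a can receive the arm. This fixes 4→8 rather than 4→6 connectivity. A direct C-alkylation of ring D would have no such control.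

**Interflavan bond and C4.** Phenol 9 comes from the MOM ether 8. The C4–H bond of 8 is cut to the tertiary alcohol 7, and the C4–C8 bond of 7 is cut to the flavanone 2 and the arene 4. The usual acid-catalysed union of a flavan-4-ol with a phloroglucinol nucleophile has two drawbacks:

- It attaches the nucleophile trans to the C2 aryl under kinetic control.
- It cannot distinguish the positions of ring D.

Adding ring D as a carbanion to the C4 carbonyl and then delivering hydride reverses the roles. The small hydride enters trans to the C2 aryl, so the two aryl groups end cis. The site of the carbanion is set by the MOM group, which marks the future O1. The precursors have one stereocentre (2) and none (4).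

**Starting materials.** Flavanone 2 is the dibenzyl ether of (S)-liquiritigenin 1, which supplies C2 of ring C. Arene 4 is the MOM ether of 3,5-bis(benzyloxy)phenol 3.

## Roads not taken

**Alternative 1:** This road removes ring D altogether. A flavan-4-yl cyclobutenone A2 is heated with a siloxyalkyne A3 that carries the C4–C3–C2–ring E chain. Ring opening to a vinylketene, addition of the alkyne, a four-electron opening and a six-electron closure form C4a–C8a, C5–C6 and C8–C8a and give the phenol A1, free only at C8a.

- Merits: every substituent of ring D is placed by the mechanism, the three oxygens are differentiated as they form, and a 4→6 isomer cannot arise. In this regiochemical certainty it is better than the chosen plan, which relies on a directed metalation (step 3) and a Claisen rearrangement (step 7).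
- Weak points: A2 needs a stereocontrolled bond from C4 of the flavan to a strained ring, with an unusual silyl enol ether. A3 already carries both lower stereocentres and needs its own asymmetric synthesis. Ring F must still be closed from A1 by displacement with inversion at the benzylic C2, next to the electron-rich ring E, where ionisation threatens the configuration.
- Comparison: the chosen plan buys its aromatic rings, is shorter, and creates the ring F stereocentres on the closed ring, where no benzylic cation is involved.

**Alternative 2:** This road cuts C4–C4a of the upper unit. In the propargyl aryl ether A5, Ph3PAuNTf2 activates the alkyne and ring A attacks the alkyne carbon that bears ring D. This closes ring C as the 2H-chromene A4 with C2 untouched. Hydrogenation of A4 would then add hydrogen to C4 on the face away from ring B and remove all benzyl groups in the same operation, giving 23.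

- Merits: the endgame is the shortest of all, and the lower unit enters whole from the chiral pool with C2 and C3 in place. In both respects it is better than the chosen plan, which spends steps 11 to 13 and a chiral borane on these two centres.
- Weak points: C2 of ring C must be made enantioselectively at a propargylic, para-alkoxybenzylic carbon and etherified with inversion. That C–O bond can ionise during etherification and again under the cationic gold catalyst. 2-Aryl-2H-chromenes can also lose C2 by electrocyclic opening. Ring A can be attacked ortho or para to its benzyloxy group (5- against 7-oxygenation). The alkyne has to be installed on the hindered C8 position.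
- Comparison: the chosen plan takes C2 of ring C from a natural flavanone, carries the ring A substitution pattern unambiguously from the start, and creates no stereocentre in its key step that could be lost there.

**Alternative 3:** This road cuts O1–C2. Under mild acid the C8a phenol of A7 opens the cis-epoxide at its benzylic carbon with inversion. This forms O1–C2, releases the C3 hydroxyl and closes ring F to give A6.

- Merits: the 2,3-cis relationship arises directly, which saves the oxidation and reduction of steps 12 and 13. The symmetric dihydroxy ring D makes the site of chain attachment unambiguous. In step count after ring closure it is better than the chosen plan.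
- Weak points: the epoxide must be made enantioselectively on a cis-disubstituted styrene-type double bond, in a molecule with free phenols and oxidant-sensitive rings. The benzylic epoxide carbon beside a dialkoxyphenyl ring opens with cationic character, so inversion may be incomplete and 2,3-trans material may form. Closure at C3 to a five-membered ring competes.
- Comparison: the chosen plan sets C2 and C3 by a concerted syn addition to a rigid ring and by a hydride reduction controlled by C2. Neither passes through a benzylic cation, and no free phenol meets an oxidant.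

Key step: step 10

## Assumptions

- 3,5-Bis(benzyloxy)phenol (3), the dibenzyl ether of phloroglucinol, is treated as a purchasable building block.
- (S)-Liquiritigenin (1) is taken as commercially available in enantiopure form.

## Route

Step 1
Reactants: 1 (S)-liquiritigenin
Product: 2 (S)-7-(benzyloxy)-2-[4-(benzyloxy)phenyl]chroman-4-one
Conditions: BnOH, PPh3, DIAD, THF, 0 °C → rt
Reagents that add atoms: benzyl alcohol, OCc1ccccc1
Why: Double Mitsunobu etherification of the two phenols; the near-neutral medium avoids the base-induced opening of ring C to the chalcone that would racemise C2, which is carried over unchanged from 1.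

Step 2
Reactants: 3 3,5-bis(benzyloxy)phenol
Product: 4 1,3-bis(benzyloxy)-5-(methoxymethoxy)benzene
Conditions: MOMCl, i-Pr2NEt, CH2Cl2, 0 °C → rt
Reagents that add atoms: chloromethyl methyl ether, COCCl
Why: Routine O-alkylation of a phenol; the MOM acetal marks the oxygen that becomes O1 of ring F and is the directing group for the metalation in step 3.

Step 3
Reactants: 4 1,3-bis(benzyloxy)-5-(methoxymethoxy)benzene, 2 (S)-7-(benzyloxy)-2-[4-(benzyloxy)phenyl]chroman-4-one
Product: 7 (2S)-7-(benzyloxy)-2-[4-(benzyloxy)phenyl]-4-[2,4-bis(benzyloxy)-6-(methoxymethoxy)phenyl]chroman-4-ol (mixture of C4 epimers), via aryllithium 5 (not isolated), via arylcerium dichloride 6 (not isolated)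
Conditions: n-BuLi, THF, 0 °C; CeCl3, THF, −78 °C; then 2, −78 → −40 °C; aq. NH4Cl
Reagents that add atoms: none
Why: Directed ortho-metalation, in which the chelating MOM group is the stronger director, should remove the ring proton flanked by OMOM and OBn (two equivalent sites) rather than the one between the two benzyl ethers; transmetalation to the organocerium reagent makes the hindered, weakly basic aryl nucleophile add to the enolisable flavanone carbonyl instead of deprotonating C3, and the C4 configuration of 7 does not matter because step 4 erases it.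

Step 4
Reactants: 7 (2S)-7-(benzyloxy)-2-[4-(benzyloxy)phenyl]-4-[2,4-bis(benzyloxy)-6-(methoxymethoxy)phenyl]chroman-4-ol
Product: 8 (2S,4S)-7-(benzyloxy)-2-[4-(benzyloxy)phenyl]-4-[2,4-bis(benzyloxy)-6-(methoxymethoxy)phenyl]chroman (2,4-cis)
Conditions: Et3SiH, TFA, CH2Cl2, −40 → 0 °C
Reagents that add atoms: none
Why: Ionic hydrogenation: acid ionises the doubly benzylic tertiary alcohol to a C4 cation stabilised by the ring A oxygens and ring D, and Et3SiH should deliver hydride along the pseudo-axial trajectory trans to the equatorial C2 aryl, so that C4 becomes (S) under control of C2 and both aryl groups sit equatorial (2,4-cis); any MOM lost here is harmless because step 5 removes it.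

Step 5
Reactants: 8 (2S,4S)-7-(benzyloxy)-2-[4-(benzyloxy)phenyl]-4-[2,4-bis(benzyloxy)-6-(methoxymethoxy)phenyl]chroman
Product: 9 3,5-bis(benzyloxy)-2-{(2S,4S)-7-(benzyloxy)-2-[4-(benzyloxy)phenyl]chroman-4-yl}phenol
Conditions: p-TsOH·H2O (cat.), MeOH/THF, 40 °C
Reagents that add atoms: none
Why: Acid-catalysed acetal exchange with methanol removes the phenolic MOM group under conditions that benzyl ethers and the benzylic C2–O1 bond of the protected flavan tolerate.

Step 6
Reactants: 9 3,5-bis(benzyloxy)-2-{(2S,4S)-7-(benzyloxy)-2-[4-(benzyloxy)phenyl]chroman-4-yl}phenol, 10 allyl bromide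
Product: 11 (2S,4S)-4-[2-(allyloxy)-4,6-bis(benzyloxy)phenyl]-7-(benzyloxy)-2-[4-(benzyloxy)phenyl]chroman
Conditions: K2CO3, DMF, 50 °C
Reagents that add atoms: none
Why: Williamson etherification of the only free phenol; the benzhydryl-type C4–H is far too weakly acidic for carbonate, so the cis configuration is safe.

Step 7
Reactants: 11 (2S,4S)-4-[2-(allyloxy)-4,6-bis(benzyloxy)phenyl]-7-(benzyloxy)-2-[4-(benzyloxy)phenyl]chroman
Product: 12 2-allyl-3,5-bis(benzyloxy)-6-{(2S,4S)-7-(benzyloxy)-2-[4-(benzyloxy)phenyl]chroman-4-yl}phenol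
Conditions: PhNEt2, 190 °C (sealed tube)
Reagents that add atoms: none
Why: Aromatic Claisen rearrangement; of the two ortho positions of the allyloxy oxygen one is C8, blocked by the upper unit, so the allyl group should migrate to C4a and free the C8a phenol, while the basic solvent suppresses cyclisation of the product to a dihydrobenzofuran.

Step 8
Reactants: 12 2-allyl-3,5-bis(benzyloxy)-6-{(2S,4S)-7-(benzyloxy)-2-[4-(benzyloxy)phenyl]chroman-4-yl}phenol, 13 3,4-bis(benzyloxy)benzoic acid
Product: 15 2-allyl-3,5-bis(benzyloxy)-6-{(2S,4S)-7-(benzyloxy)-2-[4-(benzyloxy)phenyl]chroman-4-yl}phenyl 3,4-bis(benzyloxy)benzoate, via acid chloride 14 (not isolated)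
Conditions: 13, (COCl)2, DMF (cat.), CH2Cl2, rt; then 12, Et3N, DMAP, CH2Cl2, 0 °C → rt
Reagents that add atoms: none
Why: Acylation of a hindered phenol with an aroyl chloride under DMAP catalysis; the ester lands on the oxygen that the allyl group left, which is the only free hydroxyl in 12.

Step 9
Reactants: 15 2-allyl-3,5-bis(benzyloxy)-6-{(2S,4S)-7-(benzyloxy)-2-[4-(benzyloxy)phenyl]chroman-4-yl}phenyl 3,4-bis(benzyloxy)benzoate
Product: 17 3,5-bis(benzyloxy)-2-(2-oxoethyl)-6-{(2S,4S)-7-(benzyloxy)-2-[4-(benzyloxy)phenyl]chroman-4-yl}phenyl 3,4-bis(benzyloxy)benzoate, via vicinal diol 16 (not isolated)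
Conditions: OsO4 (cat.), NaIO4, 2,6-lutidine, dioxane/H2O, rt
Reagents that add atoms: osmium tetroxide, O=[Os](=O)(=O)=O (oxygen donor, renewed by sodium periodate, [Na+].[O-]I(=O)(=O)=O)
Why: Lemieux–Johnson cleavage of the terminal alkene through the diol; the lutidine-buffered, near-neutral medium spares the aryl ester and the electron-rich rings that ozone would attack, and the aldehyde is taken on without storage.

Step 10
Reactants: 17 3,5-bis(benzyloxy)-2-(2-oxoethyl)-6-{(2S,4S)-7-(benzyloxy)-2-[4-(benzyloxy)phenyl]chroman-4-yl}phenyl 3,4-bis(benzyloxy)benzoate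
Product: 18 (2S,4S)-4-{5,7-bis(benzyloxy)-2-[3,4-bis(benzyloxy)phenyl]-4H-chromen-8-yl}-7-(benzyloxy)-2-[4-(benzyloxy)phenyl]chroman
Conditions: TiCl3, Zn–Cu couple, DME, reflux; 17 added slowly by syringe pump (high dilution); work-up over basic alumina
Reagents that add atoms: none
Why: Low-valent titanium from TiCl3 and Zn–Cu couple transfers an electron to the aldehyde, the more easily reduced carbonyl, and the titanium-bound ketyl carbon C3 attacks the carbonyl carbon C2 of the neighbouring aryl ester. This closes ring F in a 6-exo-trig mode, C3 adding to the exocyclic C=O of the ester so that the ring atoms are O1, C2, C3, C4, C4a and C8a. The titanium diolate formed is then deoxygenated on the oxophilic metal, both carbonyl oxygens leave as titanium oxide, and the C2=C3 enol ether bond of the 2-aryl-4H-chromene remains. The closest known reaction type is the titanium-induced intramolecular oxo-ester (McMurry-type) coupling that converts keto esters into cyclic enol ethers and O-acylated 2-acylphenols into benzofurans; here the tether is one carbon longer. No stereocentre is created, and C2 and C4 of the upper unit are remote and untouched. The step needs the aldehyde to react before the ester (secured by their reduction potentials), ring closure to outrun pinacol dimerisation (secured by slow addition at high dilution) and deoxygenation to outrun expulsion of the phenoxide (favoured by the strong titanium–oxygen bonds). Regiochemistry is not in question because the ester sits on the only oxygen ortho to the aldehyde arm.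

Step 11
Reactants: 18 (2S,4S)-4-{5,7-bis(benzyloxy)-2-[3,4-bis(benzyloxy)phenyl]-4H-chromen-8-yl}-7-(benzyloxy)-2-[4-(benzyloxy)phenyl]chroman
Product: 20 (2R,3S)-5,7-bis(benzyloxy)-2-[3,4-bis(benzyloxy)phenyl]-8-{(2S,4S)-7-(benzyloxy)-2-[4-(benzyloxy)phenyl]chroman-4-yl}chroman-3-ol (2,3-trans), via C3 alkylborane 19 (not isolated)
Conditions: IpcBH2 [from (+)-α-pinene], THF, −25 → 0 °C; then NaOH, H2O2, 0 °C → rt
Reagents that add atoms: hydrogen peroxide, OO
Why: Asymmetric hydroboration–oxidation of a trisubstituted aryl enol ether; boron goes to C3 (β to oxygen and away from the aryl-bearing carbon), H and B add syn so that C2 and C3 emerge trans, and the face is chosen by the chiral borane, whose known sense with 1-phenylcyclohexene [(1S,2R)-trans-2-phenylcyclohexanol] maps onto 2R,3S here; oxidation proceeds with retention.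

Step 12
Reactants: 20 (2R,3S)-5,7-bis(benzyloxy)-2-[3,4-bis(benzyloxy)phenyl]-8-{(2S,4S)-7-(benzyloxy)-2-[4-(benzyloxy)phenyl]chroman-4-yl}chroman-3-ol
Product: 21 (2R)-5,7-bis(benzyloxy)-2-[3,4-bis(benzyloxy)phenyl]-8-{(2S,4S)-7-(benzyloxy)-2-[4-(benzyloxy)phenyl]chroman-4-yl}chroman-3(4H)-one
Conditions: Dess–Martin periodinane, CH2Cl2 (water-saturated), rt
Reagents that add atoms: none
Why: Dess–Martin oxidation, the established first half of the trans-to-cis inversion of benzylated flavan-3-ols; the neutral reagent and immediate use of the crude ketone protect the enolisable C2 centre.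

Step 13
Reactants: 21 (2R)-5,7-bis(benzyloxy)-2-[3,4-bis(benzyloxy)phenyl]-8-{(2S,4S)-7-(benzyloxy)-2-[4-(benzyloxy)phenyl]chroman-4-yl}chroman-3(4H)-one
Product: 22 (2R,3R)-5,7-bis(benzyloxy)-2-[3,4-bis(benzyloxy)phenyl]-8-{(2S,4S)-7-(benzyloxy)-2-[4-(benzyloxy)phenyl]chroman-4-yl}chroman-3-ol (2,3-cis)
Conditions: LiBH(s-Bu)3, THF, −78 °C; then H2O
Reagents that add atoms: none
Why: Substrate-controlled ketone reduction; the bulky hydride should approach C3 from the face opposite ring E at C2, which places the new hydroxyl cis to the aryl group and sets C3 as (R) under control of C2.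

Step 14
Reactants: 22 (2R,3R)-5,7-bis(benzyloxy)-2-[3,4-bis(benzyloxy)phenyl]-8-{(2S,4S)-7-(benzyloxy)-2-[4-(benzyloxy)phenyl]chroman-4-yl}chroman-3-ol
Product: 23 (2R,3R)-2-(3,4-dihydroxyphenyl)-8-[(2S,4S)-7-hydroxy-2-(4-hydroxyphenyl)chroman-4-yl]chroman-3,5,7-triol (CNP0298337.1)
Conditions: H2 (1 atm), Pd(OH)2/C, THF/MeOH, rt; filtration and concentration under argon
Reagents that add atoms: none
Why: Global hydrogenolysis of six aryl benzyl ethers under neutral conditions, the standard final step for benzylated oligoflavanoids; the interflavan C–C bond and the ring C–O bonds are expected to survive at atmospheric pressure and no stereocentre is touched.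

## Compound list

1 | (S)-liquiritigenin | Oc1ccc([C@@H]2CC(=O)c3ccc(O)cc3O2)cc1 | starting material
2 | (S)-7-(benzyloxy)-2-[4-(benzyloxy)phenyl]chroman-4-one | c9ccccc9COc1ccc([C@@H]2CC(=O)c3ccc(OCc9ccccc9)cc3O2)cc1 | intermediate
3 | 3,5-bis(benzyloxy)phenol | Oc1cc(OCc2ccccc2)cc(OCc2ccccc2)c1 | starting material
4 | 1,3-bis(benzyloxy)-5-(methoxymethoxy)benzene | COCOc1cc(OCc2ccccc2)cc(OCc2ccccc2)c1 | intermediate
5 | [2,4-bis(benzyloxy)-6-(methoxymethoxy)phenyl]lithium | [Li]c1c(OCOC)cc(OCc2ccccc2)cc1OCc1ccccc1 | intermediate
6 | [2,4-bis(benzyloxy)-6-(methoxymethoxy)phenyl]cerium dichloride | Cl[Ce](Cl)c1c(OCOC)cc(OCc2ccccc2)cc1OCc1ccccc1 | intermediate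
7 | (2S)-7-(benzyloxy)-2-[4-(benzyloxy)phenyl]-4-[2,4-bis(benzyloxy)-6-(methoxymethoxy)phenyl]chroman-4-ol, C4 epimers | c9ccccc9COc1ccc([C@@H]2CC(O)(c3c(OCc9ccccc9)cc(OCc9ccccc9)cc3OCOC)c3ccc(OCc9ccccc9)cc3O2)cc1 | intermediate
8 | (2S,4S)-7-(benzyloxy)-2-[4-(benzyloxy)phenyl]-4-[2,4-bis(benzyloxy)-6-(methoxymethoxy)phenyl]chroman | c9ccccc9COc1ccc([C@@H]2C[C@H](c3c(OCc9ccccc9)cc(OCc9ccccc9)cc3OCOC)c3ccc(OCc9ccccc9)cc3O2)cc1 | intermediate
9 | 3,5-bis(benzyloxy)-2-{(2S,4S)-7-(benzyloxy)-2-[4-(benzyloxy)phenyl]chroman-4-yl}phenol | c9ccccc9COc1ccc([C@@H]2C[C@H](c3c(OCc9ccccc9)cc(OCc9ccccc9)cc3O)c3ccc(OCc9ccccc9)cc3O2)cc1 | intermediate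
10 | allyl bromide | C=CCBr | starting material
11 | (2S,4S)-4-[2-(allyloxy)-4,6-bis(benzyloxy)phenyl]-7-(benzyloxy)-2-[4-(benzyloxy)phenyl]chroman | c9ccccc9COc1ccc([C@@H]2C[C@H](c3c(OCc9ccccc9)cc(OCc9ccccc9)cc3OCC=C)c3ccc(OCc9ccccc9)cc3O2)cc1 | intermediate
12 | 2-allyl-3,5-bis(benzyloxy)-6-{(2S,4S)-7-(benzyloxy)-2-[4-(benzyloxy)phenyl]chroman-4-yl}phenol | c9ccccc9COc1ccc([C@@H]2C[C@H](c3c(OCc9ccccc9)cc(OCc9ccccc9)c(CC=C)c3O)c3ccc(OCc9ccccc9)cc3O2)cc1 | intermediate
13 | 3,4-bis(benzyloxy)benzoic acid | OC(=O)c1ccc(OCc2ccccc2)c(OCc2ccccc2)c1 | starting material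
14 | 3,4-bis(benzyloxy)benzoyl chloride | ClC(=O)c1ccc(OCc2ccccc2)c(OCc2ccccc2)c1 | intermediate
15 | 2-allyl-3,5-bis(benzyloxy)-6-{(2S,4S)-7-(benzyloxy)-2-[4-(benzyloxy)phenyl]chroman-4-yl}phenyl 3,4-bis(benzyloxy)benzoate | c9ccccc9COc1ccc([C@@H]2C[C@H](c3c(OCc9ccccc9)cc(OCc9ccccc9)c(CC=C)c3OC(=O)c3ccc(OCc9ccccc9)c(OCc9ccccc9)c3)c3ccc(OCc9ccccc9)cc3O2)cc1 | intermediate
16 | 3,5-bis(benzyloxy)-2-(2,3-dihydroxypropyl)-6-{(2S,4S)-7-(benzyloxy)-2-[4-(benzyloxy)phenyl]chroman-4-yl}phenyl 3,4-bis(benzyloxy)benzoate, carbinol epimers | c9ccccc9COc1ccc([C@@H]2C[C@H](c3c(OCc9ccccc9)cc(OCc9ccccc9)c(CC(O)CO)c3OC(=O)c3ccc(OCc9ccccc9)c(OCc9ccccc9)c3)c3ccc(OCc9ccccc9)cc3O2)cc1 | intermediate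
17 | 3,5-bis(benzyloxy)-2-(2-oxoethyl)-6-{(2S,4S)-7-(benzyloxy)-2-[4-(benzyloxy)phenyl]chroman-4-yl}phenyl 3,4-bis(benzyloxy)benzoate | c9ccccc9COc1ccc([C@@H]2C[C@H](c3c(OCc9ccccc9)cc(OCc9ccccc9)c(CC=O)c3OC(=O)c3ccc(OCc9ccccc9)c(OCc9ccccc9)c3)c3ccc(OCc9ccccc9)cc3O2)cc1 | intermediate
18 | (2S,4S)-4-{5,7-bis(benzyloxy)-2-[3,4-bis(benzyloxy)phenyl]-4H-chromen-8-yl}-7-(benzyloxy)-2-[4-(benzyloxy)phenyl]chroman | c9ccccc9COc1ccc([C@@H]2C[C@H](c3c(OCc9ccccc9)cc(OCc9ccccc9)c4c3OC(c3ccc(OCc9ccccc9)c(OCc9ccccc9)c3)=CC4)c3ccc(OCc9ccccc9)cc3O2)cc1 | intermediate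
19 | isopinocampheyl{(2S,3S)-5,7-bis(benzyloxy)-2-[3,4-bis(benzyloxy)phenyl]-8-[(2S,4S)-7-(benzyloxy)-2-(4-benzyloxyphenyl)chroman-4-yl]chroman-3-yl}borane | c9ccccc9COc1ccc([C@@H]2C[C@H](c3c(OCc9ccccc9)cc(OCc9ccccc9)c4c3O[C@H](c3ccc(OCc9ccccc9)c(OCc9ccccc9)c3)[C@@H](B[C@@H]5C[C@@H]6C[C@@H](C6(C)C)[C@H]5C)C4)c3ccc(OCc9ccccc9)cc3O2)cc1 | intermediate
20 | (2R,3S)-5,7-bis(benzyloxy)-2-[3,4-bis(benzyloxy)phenyl]-8-{(2S,4S)-7-(benzyloxy)-2-[4-(benzyloxy)phenyl]chroman-4-yl}chroman-3-ol | c9ccccc9COc1ccc([C@@H]2C[C@H](c3c(OCc9ccccc9)cc(OCc9ccccc9)c4c3O[C@H](c3ccc(OCc9ccccc9)c(OCc9ccccc9)c3)[C@@H](O)C4)c3ccc(OCc9ccccc9)cc3O2)cc1 | intermediate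
21 | (2R)-5,7-bis(benzyloxy)-2-[3,4-bis(benzyloxy)phenyl]-8-{(2S,4S)-7-(benzyloxy)-2-[4-(benzyloxy)phenyl]chroman-4-yl}chroman-3(4H)-one | c9ccccc9COc1ccc([C@@H]2C[C@H](c3c(OCc9ccccc9)cc(OCc9ccccc9)c4c3O[C@H](c3ccc(OCc9ccccc9)c(OCc9ccccc9)c3)C(=O)C4)c3ccc(OCc9ccccc9)cc3O2)cc1 | intermediate
22 | (2R,3R)-5,7-bis(benzyloxy)-2-[3,4-bis(benzyloxy)phenyl]-8-{(2S,4S)-7-(benzyloxy)-2-[4-(benzyloxy)phenyl]chroman-4-yl}chroman-3-ol | c9ccccc9COc1ccc([C@@H]2C[C@H](c3c(OCc9ccccc9)cc(OCc9ccccc9)c4c3O[C@H](c3ccc(OCc9ccccc9)c(OCc9ccccc9)c3)[C@H](O)C4)c3ccc(OCc9ccccc9)cc3O2)cc1 | intermediate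
23 | (2R,3R)-2-(3,4-dihydroxyphenyl)-8-[(2S,4S)-7-hydroxy-2-(4-hydroxyphenyl)chroman-4-yl]chroman-3,5,7-triol | Oc1ccc([C@@H]2C[C@H](c3c(O)cc(O)c4c3O[C@H](c3ccc(O)c(O)c3)[C@H](O)C4)c3ccc(O)cc3O2)cc1 | target

## Step count and least certain steps

Total steps: 14. Longest linear sequence: 13 (steps 1 and 3 to 14 from 1; equally steps 2 to 14 from 3).

**Step 10 (key step).** The most likely failure is intermolecular pinacol coupling of the aldehyde. The fragile, enolisable arylacetaldehyde may also be consumed by simple reduction or by acyl transfer with loss of the phenoxide before the diolate is deoxygenated. Fallback: the route is left at the allyl ester 15. Its ester carbonyl is methylenated with Cp2TiMe2 (toluene, 70 °C) to the 1-arylvinyl aryl ether F1. Ring-closing metathesis of the enol ether with the allyl group, using the second-generation Grubbs catalyst (toluene, 80 °C), expels ethylene and forms the same C2=C3 bond. The route is rejoined at 18.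

**Step 3.** The most likely failure is enolisation of the flavanone by the hindered 2,6-dioxygenated aryl nucleophile instead of addition. This would return starting ketone and, if the enolate opens ring C, erode C2. Incomplete site selectivity of the metalation would show up as a para-hydroxy isomer after step 5. Fallback: starting from 2, the ketone is converted with Tf2O and 2,6-di-tert-butyl-4-methylpyridine (CH2Cl2) into the enol triflate F2. Aryllithium 5 is transmetalated with ZnCl2 to the arylzinc chloride F3. Negishi coupling of F2 with F3 (Pd(OAc)2, SPhos, THF, 60 °C) gives the 4-aryl-2H-chromene F4. Et3SiH and TFA then protonate C3 and reduce the same C4 cation as in step 4. The route is rejoined at 8.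

**Step 4.** The most likely failure is insufficient facial discrimination in hydride delivery to the planar, heavily substituted C4 cation, which would give 2,4-trans material. A second risk is acid-induced opening of the benzylic C2–O1 bond followed by reduction. Fallback: starting from 7, treatment with HCl in MeOH/THF dehydrates the alcohol and removes the MOM group to give the phenolic 4-aryl-2H-chromene F5. Homogeneous hydrogenation with H2 and [Ir(cod)(PCy3)(py)]PF6 in CH2Cl2 then adds hydrogen to C3=C4 from the face away from the C2 aryl and leaves the benzyl ethers intact. The route is rejoined at 9.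

**Step 11.** The most likely failure is poor facial selectivity, because the chiral borane may be mismatched with the bias of the bulky C8 substituent or may react sluggishly with the hindered enol ether. Fallback: starting from 18, hydroboration with BH3·SMe2 followed by NaOH and H2O2 gives 20 together with its ring F diastereomer, the (2S,3R)-trans alcohol F6. The upper unit is enantiopure, so the two are diastereomers and are separated by chromatography. The route is rejoined at 20.

## Further compounds

F1 | step 10 | 2-allyl-3,5-bis(benzyloxy)-6-{(2S,4S)-7-(benzyloxy)-2-[4-(benzyloxy)phenyl]chroman-4-yl}phenyl 1-[3,4-bis(benzyloxy)phenyl]vinyl ether | c9ccccc9COc1ccc([C@@H]2C[C@H](c3c(OCc9ccccc9)cc(OCc9ccccc9)c(CC=C)c3OC(=C)c3ccc(OCc9ccccc9)c(OCc9ccccc9)c3)c3ccc(OCc9ccccc9)cc3O2)cc1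
F2 | step 3 | (S)-7-(benzyloxy)-2-[4-(benzyloxy)phenyl]-2H-chromen-4-yl trifluoromethanesulfonate | c9ccccc9COc1ccc([C@@H]2C=C(OS(=O)(=O)C(F)(F)F)c3ccc(OCc9ccccc9)cc3O2)cc1
F3 | step 3 | [2,4-bis(benzyloxy)-6-(methoxymethoxy)phenyl]zinc chloride | Cl[Zn]c1c(OCOC)cc(OCc2ccccc2)cc1OCc1ccccc1
F4 | step 3 | (S)-7-(benzyloxy)-2-[4-(benzyloxy)phenyl]-4-[2,4-bis(benzyloxy)-6-(methoxymethoxy)phenyl]-2H-chromene | c9ccccc9COc1ccc([C@@H]2C=C(c3c(OCc9ccccc9)cc(OCc9ccccc9)cc3OCOC)c3ccc(OCc9ccccc9)cc3O2)cc1
F5 | step 4 | 3,5-bis(benzyloxy)-2-{(S)-7-(benzyloxy)-2-[4-(benzyloxy)phenyl]-2H-chromen-4-yl}phenol | c9ccccc9COc1ccc([C@@H]2C=C(c3c(OCc9ccccc9)cc(OCc9ccccc9)cc3O)c3ccc(OCc9ccccc9)cc3O2)cc1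
F6 | step 11 | (2S,3R)-5,7-bis(benzyloxy)-2-[3,4-bis(benzyloxy)phenyl]-8-{(2S,4S)-7-(benzyloxy)-2-[4-(benzyloxy)phenyl]chroman-4-yl}chroman-3-ol | c9ccccc9COc1ccc([C@@H]2C[C@H](c3c(OCc9ccccc9)cc(OCc9ccccc9)c4c3O[C@@H](c3ccc(OCc9ccccc9)c(OCc9ccccc9)c3)[C@H](O)C4)c3ccc(OCc9ccccc9)cc3O2)cc1
A1 | alternative 1 | C8a phenol with the upper flavan at C8, triisopropylsilyloxy groups at C5 and C7 and the open ring F chain (3-benzyloxy, 2-triethylsilyloxy) at C4a | c9ccccc9COc1ccc([C@@H]2C[C@H](c3c(O[Si](C(C)C)(C(C)C)C(C)C)cc(O[Si](C(C)C)(C(C)C)C(C)C)c(C[C@@H](OCc9ccccc9)[C@@H](O[Si](CC)(CC)CC)c4ccc(OCc9ccccc9)c(OCc9ccccc9)c4)c3O)c3ccc(OCc9ccccc9)cc3O2)cc1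
A2 | alternative 1 | 4-{(2S)-7-(benzyloxy)-2-[4-(benzyloxy)phenyl]chroman-4-yl}-3-(triisopropylsilyloxy)cyclobut-2-en-1-one, flavan C4 configured as in A1 | c9ccccc9COc1ccc([C@@H]2C[C@H](C3C(=O)C=C3O[Si](C(C)C)(C(C)C)C(C)C)c3ccc(OCc9ccccc9)cc3O2)cc1
A3 | alternative 1 | triisopropylsilyl ynol ether of the ring F chain, 4-benzyloxy-5-[3,4-bis(benzyloxy)phenyl]-5-(triethylsilyloxy)pent-1-ynyl triisopropylsilyl ether with the chain stereocentres of A1 | CC(C)[Si](C(C)C)(C(C)C)OC#CC[C@@H](OCc1ccccc1)[C@@H](O[Si](CC)(CC)CC)c1ccc(OCc2ccccc2)c(OCc2ccccc2)c1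
A4 | alternative 2 | (2S)-7-benzyloxy-2-(4-benzyloxyphenyl)-4-(penta-O-benzylepicatechin-8-yl)-2H-chromene | c9ccccc9COc1ccc([C@@H]2C=C(c3c(OCc9ccccc9)cc(OCc9ccccc9)c4c3O[C@H](c3ccc(OCc9ccccc9)c(OCc9ccccc9)c3)[C@H](OCc9ccccc9)C4)c3ccc(OCc9ccccc9)cc3O2)cc1
A5 | alternative 2 | 3-benzyloxyphenyl ether of (R)-1-(4-benzyloxyphenyl)-3-(penta-O-benzylepicatechin-8-yl)prop-2-yn-1-ol | c9ccccc9COc1ccc([C@@H](Oc2cccc(OCc9ccccc9)c2)C#Cc3c(OCc9ccccc9)cc(OCc9ccccc9)c4c3O[C@H](c3ccc(OCc9ccccc9)c(OCc9ccccc9)c3)[C@H](OCc9ccccc9)C4)cc1
A6 | alternative 3 | penta-O-benzyl ether of the target with free C7 and C3 hydroxyls in the lower unit | c9ccccc9COc1ccc([C@@H]2C[C@H](c3c(O)cc(OCc9ccccc9)c4c3O[C@H](c3ccc(OCc9ccccc9)c(OCc9ccccc9)c3)[C@H](O)C4)c3ccc(OCc9ccccc9)cc3O2)cc1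
A7 | alternative 3 | cis-epoxide precursor, 5-benzyloxy-2-{(2S,4S)-7-(benzyloxy)-2-[4-(benzyloxy)phenyl]chroman-4-yl}-4-{[cis-3-(3,4-bis(benzyloxy)phenyl)oxiran-2-yl]methyl}benzene-1,3-diol | c9ccccc9COc1ccc([C@@H]2C[C@H](c3c(O)cc(OCc9ccccc9)c(C[C@H]5O[C@H]5c4ccc(OCc9ccccc9)c(OCc9ccccc9)c4)c3O)c3ccc(OCc9ccccc9)cc3O2)cc1
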